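The constants used here are those of an exercise; no experiment stands behind them.

Two chemists dispute one order.

    reagent + free catalyst ⇌ catalyst intermediate A (K1 = 109 /M, k1 = 34500 /M/s)
    catalyst intermediate A ⇌ catalyst intermediate B (K2 = 0.61, k2 = 5.41 /s)
    catalyst intermediate B ⇌ released group + catalyst intermediate C (K3 = 0.0027 M, k3 = 24.7 /s)
    substrate + catalyst intermediate C ⇌ catalyst intermediate D (K4 = 3100 /M, k4 = 24200 /M/s)
    catalyst intermediate D → free catalyst + product (k5 = 1020 /s)
    reagent + released group ⇌ idle adduct, settled at all times (K6 = 135 /M)
    scavenger + released group → scavenged by-product (k7 = 5320 /M/s)

substrate 1.0 mM; reagent 4.00 equiv; scavenger 1.50 equiv; free catalyst 2.5 mol%; time 15 s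

- part of the substrate that has reacted at 15 s
- share of the unused reagent that is free and not bound as idle adduct, at 15 s

- amounts and yields of released group count idle adduct too
- run time (flask): 15 s

The second chemist says [substrate] sets the rate. She lets the whole catalyst charge wait as intermediate C for substrate. The rate is then k4[substrate][catalyst], first order in substrate. Its half-life is 1.15 s, so 15 s gives >99.9% reacted.

The first chemist says the catalyst charge sets the rate. My reckoning takes his side, with reagent and substrate held at their charges. Intermediate A falls back at 317 /s, far faster than its 5.41 /s forward. So step 1 stands at balance, with intermediate A at 0.44 times free catalyst. Free catalyst is therefore the resting state. Of intermediate B, 73.6% goes forward, so intermediate A yields product at 3.98 /s. Counting free catalyst and intermediates A, B, C and D, I reckon that intermediate A holds 27.6% of the catalyst.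

The product of these two is 1.10 /s: the turnover frequency, product made per second per catalyst charged. Substrate takes up intermediate C at 24.2 /s, far above this frequency. The rate is then close to zero order in substrate and first order in catalyst. I commit to 41.2% reacted.

Scavenger at its charge removes released group as fast as it forms near 0.00344 mM. Idle adduct stays small at that level, so I expect >99.9% of the unused reagent free.

The forecast takes the first side, with 39% reacted and 99.9% free, below my figure for the substrate. Its ground: “Turnover is limited by the A→B step”.

The simulation gives 38.8% and 99.9%. The first view stands: the flask lies far below the second view's figure and averages 1.03 /s per catalyst charged, against 1.10 /s reckoned. The neighbour with 0.62 mol% of free catalyst reaches 9.98%, and the frequency gives it 10.2%. The second view's picture, catalyst standing as intermediate C, has its region late: at 150 s, with substrate at 0%, intermediate C holds 100% of the catalyst. The way back from intermediate A to reagent and free catalyst is a part of why the flask stands at 38.8%, together with the hour of the reading. Without that way back the flask reaches 90.3%, and read at 150 s it reaches 100%.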